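A direct plan would build ring A from a cyclohexenone: 3-bromo-4-hydroxybenzaldehyde A1 would be tosylated, joined by a lithium enolate aldol to 2-methoxycyclohex-2-en-1-one A2, dehydrated and isoaromatised under acid to the benzylguaiacol tosylate A3. O-Methylation, Rieche formylation to the dimethoxy aldehyde A4, BBr3, bromination to the bromocatechol aldehyde A5, hydroxide detosylation and NaBH4 would follow, about eleven steps in all.
Weak point 1: the aldol, elimination and acid isoaromatisation would spend five steps, one of them a capricious tautomerisation, on a plain guaiacol ring that can be bought as an arene.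
Weak point 2: the oxygen traffic (tosyl on and off, methyl on and off) would build nothing, and the formylation would rest on a subtle twisted-methoxy preference for its regiochemistry.
Weak point 3: the detosylation of A5 with hot KOH, one step from the end, would expose an air-sensitive bromocatecholate aldehyde to the harshest conditions of the whole plan.

**Retrosynthetic overview**
The target is cut at the bond between the bridging CH2 and C1 of ring B (the 3-bromo-4-hydroxyphenyl ring), not at the bond from CH2 to ring A.
The feature used is the 1,2-relationship on ring A between the CH2OH-bearing carbon and the carbon that bears the bridging CH2: the CH2 starts as a methyl group, and the neighbouring carbon, at the aldehyde level, steers palladium onto that methyl group through a transient imine.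
No ring is built: both benzene rings are bought intact, so the five-step ring construction disappears.
Both bromines are in place before the union (ring A by a vanillin-type bromination of a small catechol aldehyde, ring B purchased), so no bromination has to choose between two phenolic rings.
The three phenols travel as acetates and are freed by the same hydride that reduces the aldehyde, so no sulfonate, hot base or Lewis acid meets the assembled diarylmethane.

Key step: step 6

Step 1
Reactants: 1 2,3-dimethoxytoluene (1,2-dimethoxy-3-methylbenzene)
Product: 3 3,4-dimethoxy-2-methylbenzaldehyde, via alpha-chloro ether 2 (not isolated)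
Conditions: Cl2CHOMe (1.3 equiv), TiCl4 (2.0 equiv), CH2Cl2, −10 to 0 °C, 1–2 h; then ice/1 M HCl
Reagents that add atoms: dichloromethyl methyl ether, COC(Cl)Cl; water, O
Why: Rieche formylation (Friedel–Crafts type) should go para to the outer methoxy group, the only one with a free ortho position and therefore coplanar with the ring, at the carbon that is also ortho to the methyl group, the same preference that turns 1,2,3-trimethoxybenzene into 2,3,4-trimethoxybenzaldehyde; no stereocentre is formed.

Step 2
Reactants: 3 3,4-dimethoxy-2-methylbenzaldehyde
Product: 5 3,4-dihydroxy-2-methylbenzaldehyde, via cyclic bromoboronate 4 (not isolated)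
Conditions: BBr3 (3.0 equiv, 1.0 M in CH2Cl2), CH2Cl2, −78 °C to rt, 3 h; then ice-water
Reagents that add atoms: none
Why: Lewis-acid ether cleavage with BBr3 (O-coordination, then SN2 attack of bromide on methyl) should remove both aryl methyl ethers of this small, robust aldehyde, as in the conversion of veratraldehyde into protocatechualdehyde, and the aldehyde is released again on hydrolysis.

Step 3
Reactants: 5 3,4-dihydroxy-2-methylbenzaldehyde
Product: 6 5-bromo-3,4-dihydroxy-2-methylbenzaldehyde
Conditions: Br2 (1.0 equiv, dropwise in AcOH), sodium acetate (1.2 equiv), AcOH, 15–20 °C, dark, 1–2 h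
Reagents that add atoms: bromine, BrBr
Why: Electrophilic aromatic bromination should take the carbon ortho to the 4-OH group, para to the methyl group and meta to the aldehyde, as in the 5-bromination of vanillin and of protocatechualdehyde, because the only other free carbon, although para to the 3-OH group, is ortho to the deactivating aldehyde; sodium acetate takes up HBr.

Step 4
Reactants: 6 5-bromo-3,4-dihydroxy-2-methylbenzaldehyde
Product: 7 6-bromo-4-formyl-3-methyl-1,2-phenylene diacetate
Conditions: Ac2O (2.5 equiv), pyridine (3 equiv), 4-(dimethylamino)pyridine (5 mol %), CH2Cl2, 0 °C to rt, 2 h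
Reagents that add atoms: acetic anhydride, CC(=O)OC(C)=O
Why: O-Acetylation under nucleophilic catalysis by 4-(dimethylamino)pyridine should cap both phenols without touching the aldehyde, which protects the catechol from oxidation by silver and palladium salts in the key step.

Step 5
Reactants: 8 2-bromo-4-iodophenol
Product: 9 2-bromo-4-iodophenyl acetate
Conditions: Ac2O (1.2 equiv), pyridine (1.5 equiv), CH2Cl2, 0 °C to rt, 1 h
Reagents that add atoms: acetic anhydride, CC(=O)OC(C)=O
Why: O-Acetylation of the phenol keeps the oxygen of ring B from binding palladium or silver in the key step and leaves the C–I and C–Br bonds untouched.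

Step 6
Reactants: 7 6-bromo-4-formyl-3-methyl-1,2-phenylene diacetate; 9 2-bromo-4-iodophenyl acetate
Product: 11 3-[4-(acetyloxy)-3-bromobenzyl]-6-bromo-4-formyl-1,2-phenylene diacetate, via transient glycine imine 10 (not isolated)
Conditions: 9 (1.5 equiv), Pd(OAc)2 (10 mol %), glycine (40 mol %), AgOCOCF3 (1.5 equiv), (CF3)2CHOH/AcOH 9:1, 90 °C, 24–36 h
Reagents that add atoms: none
Why: Palladium-catalysed C(sp3)–H arylation with a transient directing group: glycine condenses reversibly with the aldehyde of 7 to imine 10, whose N,O-chelate brings divalent palladium to the neighbouring methyl group and palladates it by carboxylate-assisted concerted metalation–deprotonation; oxidative addition of the C–I bond of 9 gives a tetravalent palladium benzyl aryl species, C–C reductive elimination forms the bond between the bridging CH2 and C1 of ring B, AgOCOCF3 removes iodide, and hydrolysis of the imine returns glycine. The closest known reaction type is the glycine-mediated benzylic arylation of 2-methylbenzaldehydes with aryl iodides under the same Pd(OAc)2/AgOCOCF3 conditions. No ring of the product is closed (only the transient six-membered palladacycle fused to the five-membered glycinate chelate forms) and no stereocentre is created. The step needs palladation at the methyl group and not at the ring C–H ortho to the aldehyde: the bicyclic chelate favours the sp3 site, and the free ortho carbon is shielded by the adjacent bromine. It needs the C–I bond to react and the three C–Br bonds to stay: the cycle runs between divalent and tetravalent palladium, which aryl bromides should not enter under these conditions. The acetates keep the phenols away from silver and make both rings too electron-poor for a Bradsher cyclisation onto the aldehyde, and partial loss of acetate would be harmless because the next step removes all three.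

Step 7
Reactants: 11 3-[4-(acetyloxy)-3-bromobenzyl]-6-bromo-4-formyl-1,2-phenylene diacetate
Product: 13 6-bromo-3-(3-bromo-4-hydroxybenzyl)-4-(hydroxymethyl)benzene-1,2-diol (target), via triacetoxy benzyl alcohol 12 (not isolated)
Conditions: LiBH4 (5 equiv), THF, 0 °C to rt, Ar, 2–4 h; then pH 6 phosphate buffer at 0 °C, EtOAc extraction, no acid, no heat
Reagents that add atoms: none
Why: Hydride reduction with LiBH4 should convert the aldehyde into the primary alcohol within minutes and then cleave the three aryl acetates reductively (hydride addition to the acyl group, loss of phenoxide, reduction of acetaldehyde to ethoxide), while aryl bromides are inert, and the cold buffered work-up avoids quinone methide formation from the p-hydroxybenzyl alcohol; no stereocentre is formed.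

## Compound list
1 | 2,3-dimethoxytoluene (1,2-dimethoxy-3-methylbenzene) | COc1cccc(C)c1OC | starting material
2 | 1-[chloro(methoxy)methyl]-3,4-dimethoxy-2-methylbenzene (racemic) | COC(Cl)c1ccc(OC)c(OC)c1C | intermediate
3 | 3,4-dimethoxy-2-methylbenzaldehyde | O=Cc1ccc(OC)c(OC)c1C | intermediate
4 | 2-bromo-4-methyl-1,3,2-benzodioxaborole-5-carbaldehyde | O=Cc1ccc2OB(Br)Oc2c1C | intermediate
5 | 3,4-dihydroxy-2-methylbenzaldehyde | O=Cc1ccc(O)c(O)c1C | intermediate
6 | 5-bromo-3,4-dihydroxy-2-methylbenzaldehyde | O=Cc1cc(Br)c(O)c(O)c1C | intermediate
7 | 6-bromo-4-formyl-3-methyl-1,2-phenylene diacetate | O=Cc1cc(Br)c(OC(C)=O)c(OC(C)=O)c1C | intermediate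
8 | 2-bromo-4-iodophenol | Oc1ccc(I)cc1Br | starting material
9 | 2-bromo-4-iodophenyl acetate | CC(=O)Oc1ccc(I)cc1Br | intermediate
10 | N-[(E)-(3,4-diacetoxy-5-bromo-2-methylphenyl)methylidene]glycine | OC(=O)C/N=C/c1cc(Br)c(OC(C)=O)c(OC(C)=O)c1C | intermediate
11 | 3-[4-(acetyloxy)-3-bromobenzyl]-6-bromo-4-formyl-1,2-phenylene diacetate | O=Cc1cc(Br)c(OC(C)=O)c(OC(C)=O)c1Cc1ccc(OC(C)=O)c(Br)c1 | intermediate
12 | 3-[4-(acetyloxy)-3-bromobenzyl]-6-bromo-4-(hydroxymethyl)-1,2-phenylene diacetate | OCc1cc(Br)c(OC(C)=O)c(OC(C)=O)c1Cc1ccc(OC(C)=O)c(Br)c1 | intermediate
13 | 6-bromo-3-(3-bromo-4-hydroxybenzyl)-4-(hydroxymethyl)benzene-1,2-diol (achiral) | OCc1cc(Br)c(O)c(O)c1Cc1ccc(O)c(Br)c1 | target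

Total step count: 7. Longest linear sequence: 6 (steps 1, 2, 3, 4, 6, 7).

**Steps most likely to fail**

Step 6 (key step). Palladation of a methyl group flanked by an acetoxy group could be slow, the catalyst could be lost before full conversion, acetates could be shed in the hot acidic medium or transferred to the amine of glycine, and the new benzylic CH2 could be arylated a second time. The fallback gives up C–H activation for halogenation and cross-coupling; it sets out from 7 and 9 and comes back at 11. Wohl–Ziegler bromination of 7 (N-bromosuccinimide, azobisisobutyronitrile, PhCF3, 80 °C) would give 6-bromo-3-(bromomethyl)-4-formyl-1,2-phenylene diacetate F1, with competing attack on the aldehyde C–H as the main risk. Miyaura borylation of 9 at its C–I bond (bis(pinacolato)diboron, [1,1'-bis(diphenylphosphino)ferrocene]dichloropalladium, potassium acetate, dioxane, 80 °C) would give 2-bromo-4-(4,4,5,5-tetramethyl-1,3,2-dioxaborolan-2-yl)phenyl acetate F2. A Suzuki–Miyaura coupling of F1 with F2 (Pd(PPh3)4, anhydrous K3PO4, toluene, 60 °C) would then give 11, since a benzylic C–Br bond adds to zerovalent palladium faster than an aryl C–Br bond and the anhydrous base spares the acetates.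

Step 7. The boron-bound p-oxidobenzyl alkoxide could ionise to a quinone methide that hydride reduces to a methyl group, and catechol borate complexes could resist hydrolysis at the mild pH that the product needs. The fallback separates reduction from deprotection and replaces reductive ester cleavage by acyl transfer to an amine; it sets out from 11 and comes back at 13. NaBH4 (THF/H2O 9:1, 0 °C) would reduce only the aldehyde and 12 would be isolated; aminolysis with n-butylamine (THF, rt, Ar) would then move the three acetyl groups to nitrogen under neutral, non-reducing conditions and give 13. No new compound is made.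

Step 3. Bromine could oxidise the free catechol to an o-quinone, or a second bromine could enter ortho to the aldehyde. The fallback places the bromine by directed metalation before the aldehyde and the free catechol exist; it sets out from 1 and comes back at 6. Directed ortho-metalation of 1 (butyllithium, N,N,N',N'-tetramethylethylenediamine, Et2O, 0 °C), directed by the outer methoxy group, and quenching with 1,2-dibromotetrachloroethane would give 1-bromo-2,3-dimethoxy-4-methylbenzene F3. Rieche formylation (Cl2CHOMe, TiCl4, CH2Cl2, 0 °C), expected ortho to the activating methyl group and not ortho to bromine, would give 5-bromo-3,4-dimethoxy-2-methylbenzaldehyde F4. BBr3 (CH2Cl2, −78 °C to rt) would then give 6.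

## Further compounds
F1 | step 6 | 6-bromo-3-(bromomethyl)-4-formyl-1,2-phenylene diacetate | O=Cc1cc(Br)c(OC(C)=O)c(OC(C)=O)c1CBr
F2 | step 6 | 2-bromo-4-(4,4,5,5-tetramethyl-1,3,2-dioxaborolan-2-yl)phenyl acetate | CC(=O)Oc1ccc(cc1Br)B1OC(C)(C)C(C)(C)O1
F0 | step 7 | none | none
F3 | step 3 | 1-bromo-2,3-dimethoxy-4-methylbenzene | COc1c(C)ccc(Br)c1OC
F4 | step 3 | 5-bromo-3,4-dimethoxy-2-methylbenzaldehyde | O=Cc1cc(Br)c(OC)c(OC)c1C
A1 | direct plan | 3-bromo-4-hydroxybenzaldehyde | O=Cc1ccc(O)c(Br)c1
A2 | direct plan | 2-methoxycyclohex-2-en-1-one | COC1=CCCCC1=O
A3 | direct plan | 2-bromo-4-(2-hydroxy-3-methoxybenzyl)phenyl 4-methylbenzenesulfonate | COc1cccc(Cc2ccc(OS(=O)(=O)c3ccc(C)cc3)c(Br)c2)c1O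
A4 | direct plan | 2-bromo-4-(6-formyl-2,3-dimethoxybenzyl)phenyl 4-methylbenzenesulfonate | O=Cc1ccc(OC)c(OC)c1Cc2ccc(OS(=O)(=O)c3ccc(C)cc3)c(Br)c2
A5 | direct plan | 2-bromo-4-(4-bromo-6-formyl-2,3-dihydroxybenzyl)phenyl 4-methylbenzenesulfonate | O=Cc1cc(Br)c(O)c(O)c1Cc2ccc(OS(=O)(=O)c3ccc(C)cc3)c(Br)c2
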